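**Remark on the chemistry.** The target has no stereocentre, so every chiral intermediate (8, 10, 13, 14) is carried as a racemate. Atom labels follow flavone numbering: O1, C2–C4, C4a, C5–C8, C8a for rings C and A; C1'–C6' for ring B; C1''–C3'' for the prenyl chain.

## Structural features

Artoindonesianin R is a flavone: ring A, a phloroglucinol unit with free hydroxyls at C5 and C7, is fused through C4a and C8a to the 4-pyranone ring C. C2 of ring C is bonded to C1' of ring B, which carries methoxyls at C2' and C4' and a hydroxyl at C5'. C3 carries a prenyl chain (C1''H2–C2''H=C3''Me2).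

The molecule has no stereocentre, so no stereocentres stand next to each other. The route meets only a transient racemic C2 and one exocyclic alkene geometry, and both disappear when ring C becomes aromatic.

The fragile groups are:
- the trisubstituted C2''=C3'' alkene, which adds protic acid and electrophilic halogen and rules out hydrogenolysis;
- the three phenols, which are oxidisable and must be kept distinct from the two methyl ethers;
- the pyranone, which hard nucleophiles open at C2.

The real difficulty is the fully substituted C2=C3 bond, crowded by the ortho-methoxylated, electron-rich ring B on one side and the allylic chain on the other. Late C3-prenylation of a flavone or of a 1,3-diketone would be hindered and would compete with O-alkylation.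

The key step uses the fact that C4 is a carbonyl bonded to C3 while C1'' is a CH2. The C3–C1'' bond can therefore be carried as an exocyclic alkene, and that alkene can come from adding the C4–H of an aldehyde across a C3≡C1'' triple bond held to ring A through O1 and C2. The C2''=C3'' alkene rides along as the ene part of a conjugated enyne, so ring C and the prenyl group come from one carbon chain.

## Logic of the disconnections

**16 ⇒ 15.** The three O–CH2 acetal bonds at O5, O7 and O5' are cut. One acetal type on all three phenols keeps them apart from the two methyl ethers and allows a single unmasking. The skeleton is not simplified, but every earlier compound is free of acidic OH. The forward step must cleave three aryl acetals without adding acid across C2''=C3''.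

**15 ⇒ 14.** No skeletal bond is cut; one hydrogen is moved back from C1'' to C2, so that C2=C3 becomes C3=C1''. This tautomer holds a ketone with an α-alkylidene group, the retron of an alkyne hydroacylation. Ring C drops from an aromatic pyranone to a chromanone whose C3–C4 bond can be made by addition. Forward, the proton must return to C1'' and not to C3''.

**14 ⇒ 13.** The C3–C4 bond and the C1''–H bond are cut. C4 becomes an aldehyde carbon used with reversed polarity, and C3/C1'' become a triple bond. Ring C is opened, and the bicyclic core falls back to two arenes joined by an O1–C2 tether, with no hindered C3 alkylation left. Forward, the closure must be 6-exo and syn, must beat aldehyde dimerisation, and must add across the alkyne only.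

**13 ⇒ 10 + 12.** The O1–C2 ether bond is cut. This is the most convergent point, giving a ring A half and a ring B/side-chain half of similar size, with C2 as a carbinol carbon. Forward, a hydrogen-bonded phenol must be O-alkylated by a secondary, easily ionised alcohol at C2 and not at a remote carbon of the enyne.

**12 ⇒ 11.** Two O–CH2 bonds of the ring A acetals are cut. The gain is a commercial trihydroxy aldehyde. Forward, exactly one hydroxyl must stay free, the one hydrogen-bonded to the formyl group.

**10 ⇒ 8 + 9.** The sp–sp2 bond C1''–C2'' is cut. The isobutenyl group is available as a vinyl bromide, and the other piece is a terminal alkyne. Forward, a hindered, volatile vinyl bromide must couple in the presence of a free carbinol.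

**8 ⇒ 6 + 7.** The C2–C3 bond is cut. C2 becomes the carbonyl carbon of an aromatic aldehyde and C3 an acetylide. Forward, only a plain 1,2-addition is needed, and no stereocontrol.

**6 ⇒ 4 (through 5).** The C1'–C2 bond (aryl–formyl) is cut. The formyl carbon is put where a bromine sits. Forward, halogen–metal exchange must outrun ortho-deprotonation next to the acetal.

**4 ⇒ 3 ⇒ 1 (through 2).** The O–CH2 bond of the ring B acetal is cut, then the C5'–O bond is traced back to the C–CHO bond of 1. In 1 the formyl group and the bromine already sit on the carbons that become C5' and C1'. Forward, the aryl group must migrate from carbon to oxygen, which the two methoxyls ortho and para to the formyl group favour.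

## Other disconnections considered

**Alternative 1:** The cut removes ring A entirely (C8–C8a, C7–C8, C5–C6, C4a–C5). Forward, irradiation of diazoketone A2 with siloxyalkyne A3 would trigger a Wolff rearrangement, ketene–alkyne [2+2] addition, four-electron ring opening and six-electron electrocyclisation onto pyranone C5, giving A1 (a Danheiser benzannulation).
- In its favour: four C–C bonds form in one operation. The C5 hydroxyl emerges free while the C7 oxygen emerges silylated, so the two ring A oxygens are differentiated without protecting-group work. The regiochemistry follows from the polarity of A3.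
- Against it here: A2 already contains the crowded 2-aryl-3-prenyl pyranone, so the central difficulty is moved and not solved. The photolysis has to run beside the prenyl alkene and an absorbing aryl pyranone, which invites carbene or ketene capture by the alkene. A1 carries an extra C6 silicon that must be removed along with two silyl ethers.
- Comparison: on bonds formed per step the alternative is better than the chosen plan. On endgame the two are roughly equal, since each ends with a global unmasking, though A1 needs a protodesilylation as well. On step economy the chosen plan is better, because A2 would take about as many steps as the whole chosen route before ring A is even started. On structure the chosen plan makes the C3 substituent and ring C from one chain, which the alternative does not.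

**Alternative 2:** The cut is at C2–C1' and C3–C1''. Forward, the Grignard reagent A6 (made from bromide 4 of the chosen route) would add to C2 of chromone A5 under copper catalysis, and C-alkylation at C3 by a prenyl halide in the same flask would give the trans flavanone A4. Ring C would then be dehydrogenated and the acetals removed.
- In its favour: it is a three-component assembly from simple halves, and each event (copper-catalysed conjugate arylation of chromones, enolate allylation) is a known reaction type.
- Against it here: at the enolate stage the ring can open by loss of the ring A phenoxide to a chalcone. C-alkylation by a prenyl halide at a hindered centre competes with O-alkylation and with attack through the tertiary terminus. The ortho-methoxy Grignard reagent meets a chromone whose carbonyl is deactivated by the C5 oxygen. A4 is two hydrogens above the flavone, so an oxidant must be used beside the prenyl alkene and three electron-rich rings.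
- Comparison: on step economy the alternative is better, by about two or three steps. On precedent for the individual bond formations it is equal or better. On mechanism the chosen plan needs polarity reversal by a carbene but arrives at the flavone oxidation level, so only a redox-neutral proton shift is needed. On structure the chosen plan avoids forming a bond at the crowded C3 altogether. A4 has the same constitution as the compound the chosen route would pass through if its isomerisation had to be replaced by reduction and dehydrogenation.

**Alternative 3:** The cut is at C3–C4 and O1–C8a. Forward, the lithium enolate of ketone A8 would be C-acylated by acid chloride A9, and the enol oxygen of the resulting 1,3-dicarbonyl would displace an ortho fluoride to close the pyranone as A7.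
- In its favour: it forms the same C3–C4 bond as the chosen plan, with normal polarity and no catalyst. The prenyl chain is in place before ring closure. Ring C is closed directly as the aromatic pyranone, so no isomerisation step is needed, and on this point the alternative is better. The symmetrical acyl group removes any regiochemical question.
- Against it here: A7 has fluorine where the target has the C5 and C7 hydroxyls. Two C–F bonds must be exchanged for oxygen by nucleophiles that can also attack C2 and open the pyranone, and the oxygen groups introduced must then be unmasked together with the ring B allyl ether. O-acylation of the enolate is a competing path.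
- Comparison: on reliability of ring closure the alternative is equal or better. On the endgame the chosen plan is better, because the ring A oxygens are present from the start and only one unmasking remains. On step economy the two are about equal.

Key step: step 8

## Route

Step 1
Reactants: 1 5-bromo-2,4-dimethoxybenzaldehyde
Product: 3 5-bromo-2,4-dimethoxyphenol, via 5-bromo-2,4-dimethoxyphenyl formate 2 (not isolated)
Conditions: mCPBA, CH2Cl2, 0 °C to rt; then K2CO3 (cat.), MeOH, rt
Reagents that add atoms: mCPBA, OOC(=O)c1cccc(Cl)c1
Why: Dakin (Baeyer–Villiger type) oxidation; the methoxyls ortho and para to the formyl group make the aryl group migrate to oxygen, and methanolysis of the formate frees the phenol.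

Step 2
Reactants: 3 5-bromo-2,4-dimethoxyphenol
Product: 4 1-bromo-2,4-dimethoxy-5-(methoxymethoxy)benzene
Conditions: MOMCl, i-Pr2NEt, CH2Cl2, 0 °C to rt
Reagents that add atoms: chloromethyl methyl ether, COCCl
Why: O-alkylation of a phenol by an α-chloro ether; the acetal should withstand the organometallic and basic steps that follow.

Step 3
Reactants: 4 1-bromo-2,4-dimethoxy-5-(methoxymethoxy)benzene
Product: 6 2,4-dimethoxy-5-(methoxymethoxy)benzaldehyde, via [2,4-dimethoxy-5-(methoxymethoxy)phenyl]lithium 5 (not isolated)
Conditions: n-BuLi, THF, −78 °C; DMF, −78 to 0 °C; aq. NH4Cl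
Reagents that add atoms: N,N-dimethylformamide, CN(C)C=O
Why: Bromine–lithium exchange at −78 °C is much faster than ortho-deprotonation beside the acetal, and the aryllithium is formylated by DMF (Bouveault formylation).

Step 4
Reactants: 6 2,4-dimethoxy-5-(methoxymethoxy)benzaldehyde; 7 ethynylmagnesium bromide
Product: 8 1-[2,4-dimethoxy-5-(methoxymethoxy)phenyl]prop-2-yn-1-ol (racemic)
Conditions: THF, 0 °C; aq. NH4Cl
Reagents that add atoms: none
Why: Grignard 1,2-addition to a non-enolisable aromatic aldehyde; the new carbinol centre forms without control, which is acceptable because it is flattened in step 9.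

Step 5
Reactants: 8 1-[2,4-dimethoxy-5-(methoxymethoxy)phenyl]prop-2-yn-1-ol; 9 1-bromo-2-methylpropene
Product: 10 1-[2,4-dimethoxy-5-(methoxymethoxy)phenyl]-5-methylhex-4-en-2-yn-1-ol (racemic)
Conditions: Pd(PPh3)4 (cat.), CuI (cat.), Et3N, THF, 45 °C, sealed tube, excess 9
Reagents that add atoms: none
Why: Sonogashira coupling of a terminal alkyne with a vinyl bromide; the free secondary alcohol is tolerated, and degassing should suppress alkyne homocoupling.

Step 6
Reactants: 11 2,4,6-trihydroxybenzaldehyde
Product: 12 2-hydroxy-4,6-bis(methoxymethoxy)benzaldehyde
Conditions: MOMCl (2.1 equiv), i-Pr2NEt, CH2Cl2, 0 °C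
Reagents that add atoms: chloromethyl methyl ether, COCCl
Why: O-alkylation; after the para and one ortho hydroxyl have reacted, the last hydroxyl is held in a hydrogen bond to the formyl group and should be left untouched by the mild amine base.

Step 7
Reactants: 10 1-[2,4-dimethoxy-5-(methoxymethoxy)phenyl]-5-methylhex-4-en-2-yn-1-ol; 12 2-hydroxy-4,6-bis(methoxymethoxy)benzaldehyde
Product: 13 2-({1-[2,4-dimethoxy-5-(methoxymethoxy)phenyl]-5-methylhex-4-en-2-yn-1-yl}oxy)-4,6-bis(methoxymethoxy)benzaldehyde (racemic)
Conditions: PPh3, DIAD, THF, 0 °C to rt (DIAD added last); chromatography on Et3N-deactivated silica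
Reagents that add atoms: none
Why: Mitsunobu etherification; the salicylaldehyde-type phenol is acidic enough to protonate the betaine, and its phenoxide displaces the oxyphosphonium group at the carbinol carbon, which has no β-hydrogen to eliminate. The substituted alkyne terminus discourages attack at the remote carbon.

Step 8
Reactants: 13 2-({1-[2,4-dimethoxy-5-(methoxymethoxy)phenyl]-5-methylhex-4-en-2-yn-1-yl}oxy)-4,6-bis(methoxymethoxy)benzaldehyde
Product: 14 (E)-2-[2,4-dimethoxy-5-(methoxymethoxy)phenyl]-5,7-bis(methoxymethoxy)-3-(3-methylbut-2-en-1-ylidene)chroman-4-one (racemic)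
Conditions: 3-mesityl-4,5-dimethylthiazol-3-ium tetrafluoroborate (20 mol %), K2CO3 (40 mol %), degassed THF (dilute), 70 °C, sealed tube
Reagents that add atoms: none
Why: The carbene formed from the thiazolium salt and K2CO3 adds to the aldehyde of 13, and proton transfer gives the Breslow enaminol, which makes C4 an acyl anion equivalent. Its nucleophilic carbon attacks the alkyne carbon nearer the tether while the enol O–H is passed to the farther alkyne carbon through a five-membered, Conia-ene-like transition state, and collapse of the alkoxide releases the carbene. The closest known reaction type is the carbene-catalysed intramolecular hydroacylation of unactivated alkynes in 2-(propargyloxy)benzaldehydes, which gives 3-alkylidenechroman-4-ones. The one ring formed, ring C, closes in the 6-exo-dig mode; the 7-endo mode would require attack at the far alkyne carbon and is disfavoured by the short O1–C2 tether. No stereocentre is created: C2 is already present as a racemate, and syn delivery of acyl and hydrogen fixes the alkene as E (isobutenyl trans to C4, which outranks C2), a geometry that step 9 erases. The step needs cyclisation to beat benzoin dimerisation, which the two ortho oxygen substituents and the intramolecular acceptor should secure. It also needs 1,2-addition across the triple bond and not 1,4-addition across the enyne, which the short cyclic proton transfer should secure. Any material that K2CO3 already moves on toward 15 is not lost, since step 9 leads there.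

Step 9
Reactants: 14 (E)-2-[2,4-dimethoxy-5-(methoxymethoxy)phenyl]-5,7-bis(methoxymethoxy)-3-(3-methylbut-2-en-1-ylidene)chroman-4-one
Product: 15 2-[2,4-dimethoxy-5-(methoxymethoxy)phenyl]-5,7-bis(methoxymethoxy)-3-(3-methylbut-2-en-1-yl)-4H-chromen-4-one
Conditions: DBU (20 mol %), toluene, rt to 50 °C
Reagents that add atoms: none
Why: Base-mediated prototropic isomerisation of a 3-alkylidenechromanone to a 3-alkylchromone; DBU removes the C2 hydrogen (allylic, benzylic and α to oxygen), and the ion pair returns the proton to the adjacent C1'', the central carbon of the dienyl anion. The shift should be irreversible because the aromatic pyranone is formed and the new CH2 is no longer acidic toward DBU.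

Step 10
Reactants: 15 2-[2,4-dimethoxy-5-(methoxymethoxy)phenyl]-5,7-bis(methoxymethoxy)-3-(3-methylbut-2-en-1-yl)-4H-chromen-4-one
Product: 16 5,7-dihydroxy-2-(5-hydroxy-2,4-dimethoxyphenyl)-3-(3-methylbut-2-en-1-yl)-4H-chromen-4-one (artoindonesianin R)
Conditions: HCl (1.25 M in MeOH), 40 °C, monitored and stopped at full conversion
Reagents that add atoms: none
Why: Acid-catalysed acetal exchange with methanol; the C5 acetal, peri to the carbonyl, should go first and the other two follow, while the low temperature should keep the trisubstituted alkene from adding HCl or methanol. The aryl methyl ethers are inert to these conditions.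

## Compound list

1 | 5-bromo-2,4-dimethoxybenzaldehyde | COc1cc(OC)c(Br)cc1C=O | starting material
2 | 5-bromo-2,4-dimethoxyphenyl formate | COc1cc(OC)c(Br)cc1OC=O | intermediate (not isolated)
3 | 5-bromo-2,4-dimethoxyphenol | COc1cc(OC)c(Br)cc1O | intermediate
4 | 1-bromo-2,4-dimethoxy-5-(methoxymethoxy)benzene | COCOc1cc(Br)c(OC)cc1OC | intermediate
5 | [2,4-dimethoxy-5-(methoxymethoxy)phenyl]lithium | [Li]c1cc(OCOC)c(OC)cc1OC | intermediate (not isolated)
6 | 2,4-dimethoxy-5-(methoxymethoxy)benzaldehyde | O=Cc1cc(OCOC)c(OC)cc1OC | intermediate
7 | ethynylmagnesium bromide | C#C[Mg]Br | starting material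
8 | 1-[2,4-dimethoxy-5-(methoxymethoxy)phenyl]prop-2-yn-1-ol (racemic) | C#CC(O)c1cc(OCOC)c(OC)cc1OC | intermediate
9 | 1-bromo-2-methylpropene | CC(C)=CBr | starting material
10 | 1-[2,4-dimethoxy-5-(methoxymethoxy)phenyl]-5-methylhex-4-en-2-yn-1-ol (racemic) | CC(C)=CC#CC(O)c1cc(OCOC)c(OC)cc1OC | intermediate
11 | 2,4,6-trihydroxybenzaldehyde | O=Cc1c(O)cc(O)cc1O | starting material
12 | 2-hydroxy-4,6-bis(methoxymethoxy)benzaldehyde | COCOc1cc(O)c(C=O)c(OCOC)c1 | intermediate
13 | 2-({1-[2,4-dimethoxy-5-(methoxymethoxy)phenyl]-5-methylhex-4-en-2-yn-1-yl}oxy)-4,6-bis(methoxymethoxy)benzaldehyde (racemic) | CC(C)=CC#CC(Oc1cc(OCOC)cc(OCOC)c1C=O)c1cc(OCOC)c(OC)cc1OC | intermediate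
14 | (E)-2-[2,4-dimethoxy-5-(methoxymethoxy)phenyl]-5,7-bis(methoxymethoxy)-3-(3-methylbut-2-en-1-ylidene)chroman-4-one (racemic) | CC(C)=C/C=C1/C(=O)c2c(OCOC)cc(OCOC)cc2OC1c1cc(OCOC)c(OC)cc1OC | intermediate
15 | 2-[2,4-dimethoxy-5-(methoxymethoxy)phenyl]-5,7-bis(methoxymethoxy)-3-(3-methylbut-2-en-1-yl)-4H-chromen-4-one | CC(C)=CCc1c(-c2cc(OCOC)c(OC)cc2OC)oc2cc(OCOC)cc(OCOC)c2c1=O | intermediate
16 | 5,7-dihydroxy-2-(5-hydroxy-2,4-dimethoxyphenyl)-3-(3-methylbut-2-en-1-yl)-4H-chromen-4-one (artoindonesianin R) | COc1cc(OC)c(-c2oc3cc(O)cc(O)c3c(=O)c2CC=C(C)C)cc1O | target

## Step count and risks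

Total step count: 10. Longest linear sequence: 9 (steps 1–5 and 7–10, from 1 to 16); step 6 is a one-step branch.

**Step 8 (key step).** Carbene addition to the electron-rich, doubly ortho-substituted aldehyde may be slow. That would give time for base-induced propargyl-to-allenyl isomerisation at the acidic C2–H, for ionisation of the labile benzylic ether, or for 1,4-addition across the enyne. The fallback forms the same C3–C4 bond with normal polarity. From 13, a reductive alkyne–aldehyde cyclisation with zerovalent nickel (Ni(cod)2, PBu3, Et3SiH, THF) should proceed through an oxanickelacycle with syn delivery of hydrogen and give (E)-2-[2,4-dimethoxy-5-(methoxymethoxy)phenyl]-5,7-bis(methoxymethoxy)-3-(3-methylbut-2-en-1-ylidene)-4-(triethylsilyloxy)chromane F1 as a diastereomer mixture. Desilylation with TBAF in THF should give (Z)-2-[2,4-dimethoxy-5-(methoxymethoxy)phenyl]-5,7-bis(methoxymethoxy)-3-(3-methylbut-2-en-1-ylidene)chroman-4-ol F2 (same geometry; the descriptor changes only because C2 now outranks C4). Oxidation of this allylic, benzylic alcohol with MnO2 in CH2Cl2 should return the route to 14.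

**Step 7.** The oxyphosphonium intermediate of a carbinol flanked by a 2,4-dialkoxyaryl group and an enyne may ionise before the phenoxide arrives. Substitution could then occur at a remote carbon of the enyne, or the cation could attack the electron-rich ring of the phenol at carbon; the product ether is also acid-labile on silica. The fallback sets out from 8. Acetylation (Ac2O, Et3N, DMAP, CH2Cl2) should give 1-[2,4-dimethoxy-5-(methoxymethoxy)phenyl]prop-2-yn-1-yl acetate F3. Copper-catalysed propargylic substitution with 12 (CuOTf·0.5C6H6, 2,6-bis(4,5-dihydrooxazol-2-yl)pyridine, i-Pr2NEt) runs through a copper allenylidene that accepts nucleophiles only at the propargylic carbon, and should give 2-({1-[2,4-dimethoxy-5-(methoxymethoxy)phenyl]prop-2-yn-1-yl}oxy)-4,6-bis(methoxymethoxy)benzaldehyde F4. Sonogashira coupling of this terminal alkyne with 9 (Pd(PPh3)4, CuI, Et3N) should rejoin the route at 13.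

**Step 9.** The delocalised anion may be reprotonated at C3'' instead of C1'', which would move the side-chain alkene into conjugation with ring C, or deprotonation of the hindered C2–H next to the electron-rich ring B may be sluggish. The fallback replaces the proton shift by reduction and oxidation. From 14, conjugate hydride addition at C1'' (LiBH(s-Bu)3, THF, −78 °C) should give 2-[2,4-dimethoxy-5-(methoxymethoxy)phenyl]-5,7-bis(methoxymethoxy)-3-(3-methylbut-2-en-1-yl)chroman-4-one F5 as a cis/trans mixture. Dehydrogenation with DDQ in dioxane at 80 °C starts by hydride loss from C2 (benzylic and α to oxygen), so it can only form C2=C3, and should rejoin the route at 15.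

**Step 10.** Protonation of the C2''=C3'' alkene may compete with cleavage of the slower C7 and C5' acetals, giving Markovnikov addition of chloride or methanol. The fallback avoids protic acid. From 15, TMSOTf with 2,2'-bipyridyl in CH2Cl2 at 0 °C should transfer each methoxymethyl group to the pyridine nitrogen and leave 2-[2,4-dimethoxy-5-(trimethylsilyloxy)phenyl]-3-(3-methylbut-2-en-1-yl)-5,7-bis(trimethylsilyloxy)-4H-chromen-4-one F6. Addition of water then hydrolyses the silyl ethers and arrives at 16.

## Further compounds

F1 | step 8 | (E)-2-[2,4-dimethoxy-5-(methoxymethoxy)phenyl]-5,7-bis(methoxymethoxy)-3-(3-methylbut-2-en-1-ylidene)-4-(triethylsilyloxy)chromane (diastereomer mixture, racemic) | CC(C)=C/C=C1/C(O[Si](CC)(CC)CC)c2c(OCOC)cc(OCOC)cc2OC1c1cc(OCOC)c(OC)cc1OC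
F2 | step 8 | (Z)-2-[2,4-dimethoxy-5-(methoxymethoxy)phenyl]-5,7-bis(methoxymethoxy)-3-(3-methylbut-2-en-1-ylidene)chroman-4-ol (diastereomer mixture, racemic) | CC(C)=C/C=C1/C(O)c2c(OCOC)cc(OCOC)cc2OC1c1cc(OCOC)c(OC)cc1OC
F3 | step 7 | 1-[2,4-dimethoxy-5-(methoxymethoxy)phenyl]prop-2-yn-1-yl acetate (racemic) | C#CC(OC(C)=O)c1cc(OCOC)c(OC)cc1OC
F4 | step 7 | 2-({1-[2,4-dimethoxy-5-(methoxymethoxy)phenyl]prop-2-yn-1-yl}oxy)-4,6-bis(methoxymethoxy)benzaldehyde (racemic) | C#CC(Oc1cc(OCOC)cc(OCOC)c1C=O)c1cc(OCOC)c(OC)cc1OC
F5 | step 9 | 2-[2,4-dimethoxy-5-(methoxymethoxy)phenyl]-5,7-bis(methoxymethoxy)-3-(3-methylbut-2-en-1-yl)chroman-4-one (cis/trans mixture, racemic) | CC(C)=CCC1C(=O)c2c(OCOC)cc(OCOC)cc2OC1c1cc(OCOC)c(OC)cc1OC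
F6 | step 10 | 2-[2,4-dimethoxy-5-(trimethylsilyloxy)phenyl]-3-(3-methylbut-2-en-1-yl)-5,7-bis(trimethylsilyloxy)-4H-chromen-4-one | COc1cc(OC)c(-c2oc3cc(O[Si](C)(C)C)cc(O[Si](C)(C)C)c3c(=O)c2CC=C(C)C)cc1O[Si](C)(C)C
A1 | alternative 1 | 2-[2,4-dimethoxy-5-(triisopropylsilyloxy)phenyl]-5-hydroxy-3-(3-methylbut-2-en-1-yl)-7-(triisopropylsilyloxy)-6-(trimethylsilyl)-4H-chromen-4-one | COc1cc(OC)c(-c2oc3cc(O[Si](C(C)C)(C(C)C)C(C)C)c([Si](C)(C)C)c(O)c3c(=O)c2CC=C(C)C)cc1O[Si](C(C)C)(C(C)C)C(C)C
A2 | alternative 1 | 2-diazo-1-{6-[2,4-dimethoxy-5-(triisopropylsilyloxy)phenyl]-5-(3-methylbut-2-en-1-yl)-4-oxo-4H-pyran-2-yl}ethan-1-one | [N-]=[N+]=CC(=O)c1cc(=O)c(CC=C(C)C)c(-c2cc(O[Si](C(C)C)(C(C)C)C(C)C)c(OC)cc2OC)o1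
A3 | alternative 1 | triisopropyl{[(trimethylsilyl)ethynyl]oxy}silane | C[Si](C)(C)C#CO[Si](C(C)C)(C(C)C)C(C)C
A4 | alternative 2 | trans-2-[2,4-dimethoxy-5-(methoxymethoxy)phenyl]-5,7-bis(methoxymethoxy)-3-(3-methylbut-2-en-1-yl)chroman-4-one (racemic, one enantiomer drawn) | O=C1[C@H](CC=C(C)C)[C@@H](c3cc(OCOC)c(OC)cc3OC)Oc2cc(OCOC)cc(OCOC)c12
A5 | alternative 2 | 5,7-bis(methoxymethoxy)-4H-chromen-4-one | COCOc1cc(OCOC)c2c(=O)ccoc2c1
A6 | alternative 2 | [2,4-dimethoxy-5-(methoxymethoxy)phenyl]magnesium bromide | COCOc1cc([Mg]Br)c(OC)cc1OC
A7 | alternative 3 | 2-[5-(allyloxy)-2,4-dimethoxyphenyl]-5,7-difluoro-3-(3-methylbut-2-en-1-yl)-4H-chromen-4-one | CC(C)=CCc1c(-c2cc(OCC=C)c(OC)cc2OC)oc2cc(F)cc(F)c2c1=O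
A8 | alternative 3 | 1-[5-(allyloxy)-2,4-dimethoxyphenyl]-5-methylhex-4-en-1-one | CC(C)=CCCC(=O)c1cc(OCC=C)c(OC)cc1OC
A9 | alternative 3 | 2,4,6-trifluorobenzoyl chloride | O=C(Cl)c1c(F)cc(F)cc1F
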